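(Readings and results come from a simulation for substances that don't exist.)

**Bench note: Monday's flask**

1. Keep Monday's flask at 0 °C and leave its reagent charge alone until 4.0 d; step 4 reckons what it should hold then.

| setting | amber | red | Saturday's | Thursday's | Monday's |
|---|---|---|---|---|---|
| substrate | 10 mM | 10 mM | 10 mM | 10 mM | 10 mM |
| reagent | 28 mM | 44 mM | 20.0 mM | 20.0 mM | 20.0 mM |
| catalyst | 1.6 mM | 1.6 mM | 1.6 mM | 1.6 mM | 1.6 mM |
| temperature | 10 °C | 32 °C | 20 °C | 40 °C | 0 °C |
| remark | run made earlier | run made earlier |  |  |  |
| time |  |  | 4.0 d | 4.0 d | 4.0 d |

amber run (percent of the substrate charged)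

| time / d | target / % |
|---|---|
| 1.04 | 96.4 |
| 2.08 | 95.9 |
| 3.00 | 94.8 |
| 4.00 | 95.2 |
| 5.00 | 94.1 |
| 6.00 | 94.9 |

red run (percent of the substrate charged)

| time / h | target / % |
|---|---|
| 3.00 | 90.6 |
| 12.0 | 90.0 |
| 15.0 | 89.5 |
| 25.0 | 89.5 |
| 40.0 | 89.6 |
| 48.0 | 90.7 |

(standard deviation of a reading: 0.5 percentage points)



1. the flask that comes out highest in amount of target, in percent of the substrate charged, or "all alike" when all lie within 1.5 percentage points (Saturday's / Thursday's / Monday's / all alike)
2. target at the end, in percent of the substrate charged, Saturday's
3. target at the end, in percent of the substrate charged, Thursday's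
4. target at the end, in percent of the substrate charged, Monday's

2. The amber and red runs each hold near one level from the first reading, their readings averaging 95.2% and 90.0% target. The hotter red run reads lower than amber despite 4.40 equivalents of reagent against 2.80. So take a one-to-one balance, substrate + reagent ⇌ target. Its hold number is the target fraction divided by the substrate fraction left times the reagent left, each a fraction of the substrate charge. This is the equilibrium constant in charge units. The readings give 10.8 for amber, a power of ten of 1.03, and 2.57 for red, a power of 0.409.

3. Assume the power falls in a straight line with temperature. Monday's hold number, the target fraction over the product of substrate and reagent left, is then 20.7. Saturday's is 5.61 and Thursday's 1.52.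

4. With 2.00 equivalents, the balance puts target at 95.6% on Monday's, 86.4% on Saturday's and 67.0% on Thursday's. Monday's comes out highest. Amber stood level by 1.04 d at 10 °C; that Monday's arrives within 4.0 d is taken on trust.

5. The forecast also names Monday's, with 95.5% there, 86.5% on Saturday's and 70% on Thursday's, the last above this reckoning's Thursday figure; its ground: “suggests an exothermic equilibrium”.

6. The flasks give 95.8% on Monday's, 86.3% on Saturday's and 65.1% on Thursday's, so Monday's is highest.

    target → over-reaction product (k = 4.24 × 10⁻⁵ h⁻¹, Ea = 118 kJ mol⁻¹)
    substrate + reagent + catalyst ⇌ target + catalyst, rate k2*[substrate]*[reagent]*[catalyst] forward; the back reaction follows from the equilibrium constant (K = 570 M⁻¹, k = 18200 M⁻² h⁻¹, Ea = 39.0 kJ mol⁻¹, ΔH = −45.0 kJ mol⁻¹)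
    (constants at 20 °C)

7. At 4.00 d Thursday's holds 6.00% over-reaction product, less than its target gap of 31 percentage points to Monday's. A neighbour of Monday's, with 5.0 mM reagent, has 0.500 equivalents, which makes reagent the limiting reagent. At the same temperature and substrate charge, the same hold number 20.7 gives 45.9% target, and the neighbour gives 46.0%. It ends with 54% of its substrate and 8.0% of its own reagent charge still unbound.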